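The numbers in the tables are simulated from invented constants; scatter was added.

At 15.0 min the south-west flask shows target nearly stalled while dissolved substrate is still climbing.

| flask | solid substrate | partner | remark | time |
|---|---|---|---|---|
| south-west | 1.4 M | 1.54 M | the very flask that is asked about, followed so far |  |
| flask | 1.4 M | 1.54 M |  | 80 min |

- south-west (time / min: target / %, dissolved substrate / %): 4.00: 14.2, 18.2; 8.00: 31.9, 27.3; 12.0: 39.6, 37.3; 15.0: 41.9, 44.2

(each reading ± 1 percentage point)

- given per volume of solution although it is solid: solid substrate
- at the start none of the solid substrate is in solution
- dissolved substrate means what is dissolved; the solid is not counted in it

- target at 80 min, in percent of the solid substrate charged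
- concentration of dissolved substrate in solution at 8.0 min, in percent of saturation
- the change that raises the amount of target at 80 min, in percent of the solid substrate charged most ("none" if none brings more than 2 percentage points) (ash / cedar / birch / none)
- amount of target at 80 min, in percent of the solid substrate charged, after ash

Divide the gain of target per minute by the dissolved substrate present, and call this the pull; it follows partner if dissolved substrate and partner make target. The pull is 0.195 min⁻¹ between the earliest two readings and 0.0188 min⁻¹ between the latest two. Target's own use of partner lowers partner by a factor of 1.26 over that span, yet the pull falls by a larger factor of 10.4, so the readings point to something else at work. A back reaction would bend the curve the same way; this reckoning bets on a loss of partner, as a choice and not as a finding.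

With its rate of fall frozen, the pull halves every 2.23 min, which is shorter than 80 min. With dissolved substrate frozen at its latest reading, target gains a further 1.7 percentage points and ends at 43.6 %. The pull rests on a last gain of 2.3 points, which is poorly known at a scatter of 1 point, but doubling the tail moves the answer by just 1.7 points.

So this reckoning puts 39.6 % of the charged partner into target: this is the partner share. If both partner steps are first order in partner, their ratio contains no partner, and with the course of dissolved substrate held, the share stays nearly frozen when the partner charge moves. Cedar then gives 87.1 % of target, a reckoning that holds that course of dissolved substrate as it was. If ash doubles dissolved substrate early on, the odds of target against loss, reckoned at 0.656 without ash, double, and target comes to 62.4 %. Cedar stays ahead of ash; birch and saturation lie outside this reckoning.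

The forecast, reasoning that “This suggests a reversible reaction”, gives target 48 %, saturation 45 %, best change cedar, and 48 % after ash.

The flask gives target 45.6 %, saturation 44.6 %, best change cedar with a gain of 31 points, and 59.0 % after ash.

    solid substrate ⇌ dissolved substrate, rate k1*(cs1 - [dissolved substrate]) while solid is left; crystals form when [dissolved substrate] > cs1 (solubility = 0.860 M, k = 0.00270 s⁻¹)
    dissolved substrate + partner → target (k = 0.00520 L mol⁻¹ s⁻¹)
    solid substrate → decomposition product (k = 1.90 × 10⁻⁶ s⁻¹)
    partner → decomposed reagent (k = 0.00180 s⁻¹)

In the flask, dissolving, target making and the loss of partner ran side by side while partner lasted, with 23.4 % of it present at 8.00 min and 0 % at 40.0 min. From then on the flask held 45.6 % of target beside 54.3 % of dissolved substrate, with 0 % of partner left, so partner was the limiting reagent. Its partner share came to 41.5 %, with 0.901 M of decomposed reagent formed. For the neighbour charged with 0.39 M of partner, the reckoned share gives 11.0 % of target, and that neighbour gives 13.1 %.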